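## Retrosynthetic overview

1. Target 25 ⇒ ester C–O bond: macrocyclic alcohol 19 plus O-silylated vanillic acid 22 (the arene is bought intact, never built).
2. 19 ⇒ Wittig methylenation (C1=CH2) of the macrocyclic (E)-enone 17.
3. 17 ⇒ the only ring-forming event: intramolecular Horner–Wadsworth–Emmons closure (C2=C3) of keto-phosphonate aldehyde 16 to the 11-membered carbocycle.
4. 16 ⇒ C10–C11 bond by alkylating allylic bromide 11 with the dianion of dimethyl (2-oxopropyl)phosphonate 12.
5. 11 ⇒ key fragment union C4–C5: enantioselective Mukaiyama aldol of aldehyde 4 (from geranyl acetate 1) with isobutyrate ketene acetal 5, which sets the single stereocentre (R).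

Assumption: ring atoms are numbered C1 (bears =CH2), C2=C3, C4 (CMe2), C5 (carbinol, R), C6, C7, C8(Me)=C9, C10, C11; the L-valine-derived boron promoter is taken to give the 3R aldol, as for unbranched aliphatic aldehydes (to be confirmed by Mosher ester analysis of 7). TBS = tert-butyldimethylsilyl, TES = triethylsilyl.

## Route

Step 1
Reactants: 1 geranyl acetate
Product: 2 (2E)-5-(3,3-dimethyloxiran-2-yl)-3-methylpent-2-en-1-yl acetate (racemic 6,7-epoxide)
Conditions: mCPBA (1.05 eq), CH2Cl2, 0 °C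
Reagents that add atoms: mCPBA, OOC(=O)c1cccc(Cl)c1
Why: Prilezhaev epoxidation picks the electron-rich remote trisubstituted alkene over the 2,3-alkene deactivated by the allylic acetate; the epoxide configuration is irrelevant because this carbon is excised next.

Step 2
Reactants: 2 racemic 6,7-epoxygeranyl acetate
Product: 4 (2E)-3-methyl-6-oxohex-2-en-1-yl acetate, via vicinal diol 3 (not isolated)
Conditions: H5IO6 (1.1 eq), THF/Et2O, 0 °C
Reagents that add atoms: none
Why: Acid-mediated epoxide hydration followed by Malaprade glycol cleavage; water enters at the tertiary carbon and that oxygen leaves in acetone, so the aldehyde keeps the epoxide oxygen, and the (E)-alkene and acetate are untouched.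

Step 3
Reactants: 4 (2E)-3-methyl-6-oxohex-2-en-1-yl acetate; 5 1-methoxy-2-methyl-1-(trimethylsilyloxy)prop-1-ene
Product: 7 methyl (3R,6E)-8-acetoxy-3-hydroxy-2,2,6-trimethyloct-6-enoate, via trimethylsilyl aldolate 6 (not isolated)
Conditions: N-Ts-L-valine (1.1 eq), BH3·THF (1.0 eq), CH2Cl2, 0 °C→rt; then 4, 5, −78 °C; 1 M HCl, THF
Reagents that add atoms: none
Why: Intermolecular Mukaiyama aldol (Kiyooka variant): the aldehyde bound to the (S)-valine oxazaborolidinone is attacked on its exposed si face through an open transition state, forming the C4–C5 bond, the quaternary carbon and the 3R carbinol (about 90% ee or better expected).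

Step 4
Reactants: 7 methyl (3R,6E)-8-acetoxy-3-hydroxy-2,2,6-trimethyloct-6-enoate
Product: 8 methyl (3R,6E)-8-acetoxy-3-[(tert-butyldimethylsilyl)oxy]-2,2,6-trimethyloct-6-enoate
Conditions: TBSOTf (1.5 eq), 2,6-lutidine, CH2Cl2, −78→0 °C
Reagents that add atoms: TBSOTf, CC(C)(C)[Si](C)(C)OS(=O)(=O)C(F)(F)F
Why: Silyl triflate silylation is strong enough for the hindered neopentyl-type secondary alcohol and does not touch the stereocentre or either ester.

Step 5
Reactants: 8 methyl (3R,6E)-8-acetoxy-3-[(tert-butyldimethylsilyl)oxy]-2,2,6-trimethyloct-6-enoate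
Product: 9 (2E,6R)-6-[(tert-butyldimethylsilyl)oxy]-3,7,7-trimethyloct-2-ene-1,8-diol
Conditions: i-Bu2AlH (5 eq), CH2Cl2, −78→0 °C; aq potassium sodium tartrate
Reagents that add atoms: none
Why: Exhaustive aluminium hydride reduction removes the acetate and takes the hindered methyl ester to the neopentyl alcohol in one operation, with the silyl ether and alkene inert.

Step 6
Reactants: 9 (2E,6R)-6-[(tert-butyldimethylsilyl)oxy]-3,7,7-trimethyloct-2-ene-1,8-diol
Product: 10 (3R,6E)-8-bromo-3-[(tert-butyldimethylsilyl)oxy]-2,2,6-trimethyloct-6-en-1-ol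
Conditions: NBS (1.5 eq), Me2S (1.8 eq), CH2Cl2, −30→0 °C
Reagents that add atoms: NBS, BrN1C(=O)CCC1=O
Why: Corey–Kim halogenation converts only the allylic alcohol, since the neopentyl alkoxysulfonium cannot undergo SN2 and reverts to the alcohol on work-up; it proceeds without allylic transposition, so the (E)-geometry is kept.

Step 7
Reactants: 10 (3R,6E)-8-bromo-3-[(tert-butyldimethylsilyl)oxy]-2,2,6-trimethyloct-6-en-1-ol
Product: 11 tert-butyl{[(3R,6E)-8-bromo-2,2,6-trimethyl-1-(triethylsilyloxy)oct-6-en-3-yl]oxy}dimethylsilane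
Conditions: TESOTf (1.2 eq), 2,6-lutidine, CH2Cl2, −78 °C
Reagents that add atoms: TESOTf, CC[Si](CC)(CC)OS(=O)(=O)C(F)(F)F
Why: Low-temperature silylation with a hindered base caps the primary alcohol without attacking the allylic bromide, so the strongly basic next step cannot trigger 1,3-O-to-O migration of the TBS group.

Step 8
Reactants: 11 the TES-protected allylic bromide; 12 dimethyl (2-oxopropyl)phosphonate
Product: 14 dimethyl [(5E,9R)-9-[(tert-butyldimethylsilyl)oxy]-6,10,10-trimethyl-2-oxo-11-(triethylsilyloxy)undec-5-en-1-yl]phosphonate, via phosphonate dianion 13 (not isolated)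
Conditions: 12 (2.0 eq), NaH (2.0 eq), THF, 0 °C; n-BuLi (2.0 eq), 0 °C; then 11, 0 °C→rt; aq NH4Cl
Reagents that add atoms: none
Why: γ-Alkylation of a β-keto phosphonate dianion: the more basic terminal carbanion displaces the primary allylic bromide by SN2, forming C10–C11 and installing the complete olefination handle.

Step 9
Reactants: 14 the TES-protected keto phosphonate
Product: 15 dimethyl [(5E,9R)-9-[(tert-butyldimethylsilyl)oxy]-11-hydroxy-6,10,10-trimethyl-2-oxoundec-5-en-1-yl]phosphonate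
Conditions: AcOH/THF/H2O 3:1:1, rt
Reagents that add atoms: none
Why: Selective acidic desilylation: a primary TES ether hydrolyses far faster than the hindered secondary TBS ether.

Step 10
Reactants: 15 the hydroxy keto phosphonate
Product: 16 dimethyl [(5E,9R)-9-[(tert-butyldimethylsilyl)oxy]-6,10,10-trimethyl-2,11-dioxoundec-5-en-1-yl]phosphonate
Conditions: Dess–Martin periodinane (1.5 eq), CH2Cl2, 0 °C→rt
Reagents that add atoms: none
Why: Dess–Martin oxidation tolerates the β-keto phosphonate and gives an α-quaternary aldehyde that can neither enolise nor β-eliminate.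

Step 11
Reactants: 16 the keto-phosphonate aldehyde
Product: 17 (2E,5R,8E)-5-[(tert-butyldimethylsilyl)oxy]-4,4,8-trimethylcycloundeca-2,8-dien-1-one
Conditions: K2CO3 (6 eq), 18-crown-6 (12 eq), toluene, 80 °C, syringe-pump addition to 1 mM
Reagents that add atoms: none
Why: Intramolecular Horner–Wadsworth–Emmons olefination at high dilution closes the 11-membered ring onto a non-enolisable aldehyde and gives the (E)-enone under the usual thermodynamic control of stabilised phosphonates.

Step 12
Reactants: 17 the macrocyclic (E)-enone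
Product: 18 tert-butyldimethyl{[(1R,3E,8E)-2,2,9-trimethyl-5-methylidenecycloundeca-3,8-dien-1-yl]oxy}silane
Conditions: Ph3PCH3Br (4 eq), KOt-Bu (3.8 eq), THF, 0 °C→rt
Reagents that add atoms: methyltriphenylphosphonium bromide, C[P+](c1ccccc1)(c1ccccc1)c1ccccc1.[Br-]
Why: Wittig methylenation adds 1,2 to the enone carbonyl, because the β-carbon is neopentyl-shielded and there is no γ-hydrogen for deconjugation, giving the cross-conjugated exocyclic diene.

Step 13
Reactants: 18 the silyl-protected triene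
Product: 19 (1R,3E,8E)-2,2,9-trimethyl-5-methylidenecycloundeca-3,8-dien-1-ol
Conditions: Bu4NF (3 eq), THF, 50 °C
Reagents that add atoms: none
Why: Fluoride-driven desilylation cleaves the Si–O bond only, so the carbinol configuration is retained and the acid-sensitive triene sees no acid.

Step 14
Reactants: 20 vanillic acid
Product: 22 4-[(tert-butyldimethylsilyl)oxy]-3-methoxybenzoic acid, via bis-silylated silyl ester 21 (not isolated)
Conditions: TBSCl (2.4 eq), imidazole (5 eq), DMF, rt; then AcOH/THF/H2O, rt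
Reagents that add atoms: TBSCl, CC(C)(C)[Si](C)(C)Cl
Why: Exhaustive silylation followed by selective hydrolysis of the far more labile silyl ester leaves the aryl silyl ether as phenol protection.

Step 15
Reactants: 19 the macrocyclic alcohol; 22 4-[(tert-butyldimethylsilyl)oxy]-3-methoxybenzoic acid
Product: 24 (1R,3E,8E)-2,2,9-trimethyl-5-methylidenecycloundeca-3,8-dien-1-yl 4-[(tert-butyldimethylsilyl)oxy]-3-methoxybenzoate, via Yamaguchi mixed anhydride 23 (not isolated)
Conditions: 22 (1.5 eq), 2,4,6-trichlorobenzoyl chloride (1.5 eq), Et3N (3 eq), toluene, rt; then 19, DMAP (2 eq), 60 °C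
Reagents that add atoms: none
Why: Yamaguchi esterification: DMAP attacks the unhindered aroyl carbonyl of the mixed anhydride and the resulting acylpyridinium acylates the hindered secondary alcohol on oxygen, so C5 keeps its R configuration.

Step 16
Reactants: 24 the silyl-protected vanillate ester
Product: 25 (1R,3E,8E)-2,2,9-trimethyl-5-methylidenecycloundeca-3,8-dien-1-yl 4-hydroxy-3-methoxybenzoate (target)
Conditions: Bu4NF (1.1 eq), AcOH (1.1 eq), THF, 0 °C
Reagents that add atoms: none
Why: Buffered fluoride cleaves the very labile aryl silyl ether within minutes and leaves the hindered benzoate ester and the triene intact.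

## Compound list

1 | geranyl acetate, (2E)-3,7-dimethylocta-2,6-dien-1-yl acetate | CC(C)=CCC/C(C)=C/COC(C)=O | starting material
2 | (2E)-5-(3,3-dimethyloxiran-2-yl)-3-methylpent-2-en-1-yl acetate (racemic) | CC1(C)OC1CC/C(C)=C/COC(C)=O | intermediate
3 | (2E)-6,7-dihydroxy-3,7-dimethyloct-2-en-1-yl acetate (racemic, not isolated) | CC(C)(O)C(O)CC/C(C)=C/COC(C)=O | intermediate
4 | (2E)-3-methyl-6-oxohex-2-en-1-yl acetate | O=CCC/C(C)=C/COC(C)=O | intermediate
5 | 1-methoxy-2-methyl-1-(trimethylsilyloxy)prop-1-ene | COC(O[Si](C)(C)C)=C(C)C | starting material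
6 | methyl (3R,6E)-8-acetoxy-2,2,6-trimethyl-3-(trimethylsilyloxy)oct-6-enoate (not isolated) | COC(=O)C(C)(C)[C@H](O[Si](C)(C)C)CC/C(C)=C/COC(C)=O | intermediate
7 | methyl (3R,6E)-8-acetoxy-3-hydroxy-2,2,6-trimethyloct-6-enoate | COC(=O)C(C)(C)[C@H](O)CC/C(C)=C/COC(C)=O | intermediate
8 | methyl (3R,6E)-8-acetoxy-3-[(tert-butyldimethylsilyl)oxy]-2,2,6-trimethyloct-6-enoate | COC(=O)C(C)(C)[C@H](O[Si](C)(C)C(C)(C)C)CC/C(C)=C/COC(C)=O | intermediate
9 | (2E,6R)-6-[(tert-butyldimethylsilyl)oxy]-3,7,7-trimethyloct-2-ene-1,8-diol | OCC(C)(C)[C@H](O[Si](C)(C)C(C)(C)C)CC/C(C)=C/CO | intermediate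
10 | (3R,6E)-8-bromo-3-[(tert-butyldimethylsilyl)oxy]-2,2,6-trimethyloct-6-en-1-ol | OCC(C)(C)[C@H](O[Si](C)(C)C(C)(C)C)CC/C(C)=C/CBr | intermediate
11 | tert-butyl{[(3R,6E)-8-bromo-2,2,6-trimethyl-1-(triethylsilyloxy)oct-6-en-3-yl]oxy}dimethylsilane | CC[Si](CC)(CC)OCC(C)(C)[C@H](O[Si](C)(C)C(C)(C)C)CC/C(C)=C/CBr | intermediate
12 | dimethyl (2-oxopropyl)phosphonate | CC(=O)CP(=O)(OC)OC | starting material
13 | sodium lithium 1,3-dianion of dimethyl (2-oxopropyl)phosphonate (not isolated) | [Na+].[Li+].[CH2-]C(=O)[CH-]P(=O)(OC)OC | intermediate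
14 | dimethyl [(5E,9R)-9-[(tert-butyldimethylsilyl)oxy]-6,10,10-trimethyl-2-oxo-11-(triethylsilyloxy)undec-5-en-1-yl]phosphonate | CC[Si](CC)(CC)OCC(C)(C)[C@H](O[Si](C)(C)C(C)(C)C)CC/C(C)=C/CCC(=O)CP(=O)(OC)OC | intermediate
15 | dimethyl [(5E,9R)-9-[(tert-butyldimethylsilyl)oxy]-11-hydroxy-6,10,10-trimethyl-2-oxoundec-5-en-1-yl]phosphonate | OCC(C)(C)[C@H](O[Si](C)(C)C(C)(C)C)CC/C(C)=C/CCC(=O)CP(=O)(OC)OC | intermediate
16 | dimethyl [(5E,9R)-9-[(tert-butyldimethylsilyl)oxy]-6,10,10-trimethyl-2,11-dioxoundec-5-en-1-yl]phosphonate | O=CC(C)(C)[C@H](O[Si](C)(C)C(C)(C)C)CC/C(C)=C/CCC(=O)CP(=O)(OC)OC | intermediate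
17 | (2E,5R,8E)-5-[(tert-butyldimethylsilyl)oxy]-4,4,8-trimethylcycloundeca-2,8-dien-1-one | O=C1/C=C/C(C)(C)[C@H](O[Si](C)(C)C(C)(C)C)CC/C(C)=C/CC1 | intermediate
18 | tert-butyldimethyl{[(1R,3E,8E)-2,2,9-trimethyl-5-methylidenecycloundeca-3,8-dien-1-yl]oxy}silane | C=C1/C=C/C(C)(C)[C@H](O[Si](C)(C)C(C)(C)C)CC/C(C)=C/CC1 | intermediate
19 | (1R,3E,8E)-2,2,9-trimethyl-5-methylidenecycloundeca-3,8-dien-1-ol | C=C1/C=C/C(C)(C)[C@H](O)CC/C(C)=C/CC1 | intermediate
20 | vanillic acid (4-hydroxy-3-methoxybenzoic acid) | COc1cc(C(=O)O)ccc1O | starting material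
21 | tert-butyldimethylsilyl 4-[(tert-butyldimethylsilyl)oxy]-3-methoxybenzoate (not isolated) | COc1cc(C(=O)O[Si](C)(C)C(C)(C)C)ccc1O[Si](C)(C)C(C)(C)C | intermediate
22 | 4-[(tert-butyldimethylsilyl)oxy]-3-methoxybenzoic acid | COc1cc(C(=O)O)ccc1O[Si](C)(C)C(C)(C)C | intermediate
23 | 4-[(tert-butyldimethylsilyl)oxy]-3-methoxybenzoic 2,4,6-trichlorobenzoic anhydride (not isolated) | COc1cc(C(=O)OC(=O)c2c(Cl)cc(Cl)cc2Cl)ccc1O[Si](C)(C)C(C)(C)C | intermediate
24 | (1R,3E,8E)-2,2,9-trimethyl-5-methylidenecycloundeca-3,8-dien-1-yl 4-[(tert-butyldimethylsilyl)oxy]-3-methoxybenzoate | C=C1/C=C/C(C)(C)[C@H](OC(=O)c2ccc(O[Si](C)(C)C(C)(C)C)c(OC)c2)CC/C(C)=C/CC1 | intermediate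
25 | (1R,3E,8E)-2,2,9-trimethyl-5-methylidenecycloundeca-3,8-dien-1-yl 4-hydroxy-3-methoxybenzoate | C=C1/C=C/C(C)(C)[C@H](OC(=O)c2ccc(O)c(OC)c2)CC/C(C)=C/CC1 | target

## Step count and risks

Total steps: 16. Longest linear sequence: 15 (steps 1–13, then 15 and 16; step 14 is a one-step side branch).

Most likely to fail:

**Step 11, macrocyclising olefination.** An 11-membered ring is strained, and oligomerisation or a sluggish reaction of the neopentyl aldehyde could dominate. The fallback closes the same ring by a Nozaki–Hiyama–Kishi reaction and sets out from bromide 11. Alkylation of 11 with LiCH2CN (MeCN, LiN(i-Pr)2, THF, −78 °C) gives the homologated nitrile F1. Cleavage of the TES ether (AcOH/THF/H2O) gives the hydroxy nitrile F2, and Dess–Martin oxidation gives the aldehyde nitrile F3. Takai olefination (CrCl2, CHI3, THF) gives the (E)-vinyl iodide F4, and reduction of the nitrile (i-Bu2AlH, toluene, −78 °C, then aqueous acid) gives the iodo aldehyde F5. Cyclisation with CrCl2 and catalytic NiCl2 in DMSO at high dilution gives the macrocyclic allylic alcohol F6, and MnO2 oxidation brings the material back to the route at enone 17.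

**Step 3, enantioselective aldol.** The enantiomeric excess or the sense of induction with this functionalised aldehyde may fall short. The fallback keeps the aldol union but moves stereocontrol to a reduction, and sets out from aldehyde 4. Addition of the lithium enolate of methyl isobutyrate (LiN(i-Pr)2, THF, −78 °C) gives the racemic aldol F7. Dess–Martin oxidation gives the β-keto ester F8. Reduction with catecholborane and 20 mol % (S)-2-methyl-CBS-oxazaborolidine (toluene, −78 °C), with the quaternary carbon as the large group, delivers the 3R alcohol and returns to the route at 7.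

**Step 12, methylenation.** Enolisation of the macrocyclic enone by the basic ylide could stall conversion. The fallback is a two-stage Peterson olefination and sets out from enone 17. 1,2-Addition of Me3SiCH2Li with CeCl3 (THF, −78 °C) gives the β-hydroxysilane F9. Syn-elimination with KH in THF returns to the route at triene 18.

## Further compounds

F1 | step 11 | (4E,8R)-8-[(tert-butyldimethylsilyl)oxy]-5,9,9-trimethyl-10-(triethylsilyloxy)dec-4-enenitrile | CC[Si](CC)(CC)OCC(C)(C)[C@H](O[Si](C)(C)C(C)(C)C)CC/C(C)=C/CCC#N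
F2 | step 11 | (4E,8R)-8-[(tert-butyldimethylsilyl)oxy]-10-hydroxy-5,9,9-trimethyldec-4-enenitrile | OCC(C)(C)[C@H](O[Si](C)(C)C(C)(C)C)CC/C(C)=C/CCC#N
F3 | step 11 | (4E,8R)-8-[(tert-butyldimethylsilyl)oxy]-5,9,9-trimethyl-10-oxodec-4-enenitrile | O=CC(C)(C)[C@H](O[Si](C)(C)C(C)(C)C)CC/C(C)=C/CCC#N
F4 | step 11 | (4E,8R,10E)-8-[(tert-butyldimethylsilyl)oxy]-11-iodo-5,9,9-trimethylundeca-4,10-dienenitrile | I/C=C/C(C)(C)[C@H](O[Si](C)(C)C(C)(C)C)CC/C(C)=C/CCC#N
F5 | step 11 | (4E,8R,10E)-8-[(tert-butyldimethylsilyl)oxy]-11-iodo-5,9,9-trimethylundeca-4,10-dienal | I/C=C/C(C)(C)[C@H](O[Si](C)(C)C(C)(C)C)CC/C(C)=C/CCC=O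
F6 | step 11 | (2E,5R,8E)-5-[(tert-butyldimethylsilyl)oxy]-4,4,8-trimethylcycloundeca-2,8-dien-1-ol (epimer mixture at C1) | OC1/C=C/C(C)(C)[C@H](O[Si](C)(C)C(C)(C)C)CC/C(C)=C/CC1
F7 | step 3 | methyl (6E)-8-acetoxy-3-hydroxy-2,2,6-trimethyloct-6-enoate (racemic) | COC(=O)C(C)(C)C(O)CC/C(C)=C/COC(C)=O
F8 | step 3 | methyl (6E)-8-acetoxy-2,2,6-trimethyl-3-oxooct-6-enoate | COC(=O)C(C)(C)C(=O)CC/C(C)=C/COC(C)=O
F9 | step 12 | (2E,5R,8E)-5-[(tert-butyldimethylsilyl)oxy]-4,4,8-trimethyl-1-[(trimethylsilyl)methyl]cycloundeca-2,8-dien-1-ol (epimer mixture at C1) | C[Si](C)(C)CC1(O)/C=C/C(C)(C)[C@H](O[Si](C)(C)C(C)(C)C)CC/C(C)=C/CC1
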